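The 5-hydroxyindole is disconnected across C3a–C7a and C4–C5, so that its benzene ring (C4 to C7a) comes from a furan and a terminal alkyne. The furan oxygen becomes the C5 hydroxyl, para to C7a, which is why this indole alone carries a free phenol. One thermal operation on an N-Boc-N-(2-furyl)amine, tethered through CH2 to a tertiary propargylic carbinol that bears the central tetramethoxyphenyl ring, should close the six-membered ring and the pyrrole ring, open the oxygen bridge, aromatise, dehydrate and shed both Boc groups. The methoxyindole is attached earlier by a Negishi coupling, and the carbinol is assembled by Weinreb acylation and ethynyl Grignard addition.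

Key step: step 8

Remark: carbinol 22 is racemic (one enantiomer is drawn), its only stereocentre is erased in step 8 and the target is achiral; 2-bromo-N-methoxy-N-methylacetamide 5 is taken as a commercial reagent.

Step 1
Reactants: 1 2-furoic acid
Product: 4 tert-butyl furan-2-ylcarbamate, via furan-2-carbonyl azide 2 (not isolated), via 2-isocyanatofuran 3 (not isolated)
Conditions: (PhO)2P(O)N3, Et3N, t-BuOH, reflux
Reagents that add atoms: diphenylphosphoryl azide, [N-]=[N+]=NP(=O)(Oc1ccccc1)Oc1ccccc1; tert-butanol, CC(C)(C)O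
Why: Curtius rearrangement, in which acyl azide 2 loses N2 on heating with migration of the furyl group to nitrogen and tert-butanol traps isocyanate 3 as the Boc carbamate, the usual way to handle the unstable 2-aminofuran in protected form.

Step 2
Reactants: 4 tert-butyl furan-2-ylcarbamate; 5 2-bromo-N-methoxy-N-methylacetamide
Product: 7 tert-butyl furan-2-yl{2-[methoxy(methyl)amino]-2-oxoethyl}carbamate, via sodium carbamate salt 6 (not isolated)
Conditions: NaH (1.05 equiv), DMF, 0 °C; then 5, 0 °C to rt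
Reagents that add atoms: none
Why: SN2 N-alkylation of the soft, weakly basic carbamate anion 6 by a primary bromide activated by the adjacent amide carbonyl, which should leave the Weinreb amide untouched and delivers the glycine unit in one step.

Step 3
Reactants: 8 1,2,4,5-tetramethoxybenzene
Product: 10 1,4-dibromo-2,3,5,6-tetramethoxybenzene, via 3-bromo-1,2,4,5-tetramethoxybenzene 9 (not isolated)
Conditions: Br2 (2.2 equiv), CH2Cl2, 0 °C to rt
Reagents that add atoms: bromine, BrBr
Why: Electrophilic aromatic bromination, in which the only two free positions are each flanked by two methoxy groups, so twofold substitution through 9 should stop at the para-dibromide.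

Step 4
Reactants: 11 5-methoxy-1H-indole
Product: 13 tert-butyl 3-iodo-5-methoxyindole-1-carboxylate, via 3-iodo-5-methoxy-1H-indole 12 (not isolated)
Conditions: I2, KOH, DMF, rt; aq. Na2S2O3 wash; crude then Boc2O, DMAP (cat.), CH2Cl2, rt
Reagents that add atoms: iodine, II; di-tert-butyl dicarbonate, CC(C)(C)OC(=O)OC(=O)OC(C)(C)C
Why: Electrophilic iodination at C3, the most nucleophilic indole carbon, followed by DMAP-catalysed N-acylation, which stabilises the labile 3-iodoindole 12 for handling.

Step 5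
Reactants: 10 1,4-dibromo-2,3,5,6-tetramethoxybenzene; 13 tert-butyl 3-iodo-5-methoxyindole-1-carboxylate
Product: 16 tert-butyl 3-(4-bromo-2,3,5,6-tetramethoxyphenyl)-5-methoxyindole-1-carboxylate, via (4-bromo-2,3,5,6-tetramethoxyphenyl)lithium 14 (not isolated), via (4-bromo-2,3,5,6-tetramethoxyphenyl)zinc chloride 15 (not isolated)
Conditions: 10 (1.3 equiv), n-BuLi (1.0 equiv per 10), THF, –78 °C; ZnCl2, –78 °C to rt; then 13, Pd(PPh3)4 (5 mol %), THF, 55 °C
Reagents that add atoms: none
Why: Negishi coupling, in which one equivalent of n-BuLi exchanges a single bromine, transmetalation gives arylzinc 15, and zerovalent palladium inserts into the weak C–I bond of 13 far faster than into the hindered, electron-rich C–Br bonds of 15 or 16, so the coupling should stop at the monoarylated bromide.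

Step 6
Reactants: 16 tert-butyl 3-(4-bromo-2,3,5,6-tetramethoxyphenyl)-5-methoxyindole-1-carboxylate; 7 tert-butyl furan-2-yl{2-[methoxy(methyl)amino]-2-oxoethyl}carbamate
Product: 19 tert-butyl 3-{4-[N-(tert-butoxycarbonyl)-N-(furan-2-yl)glycyl]-2,3,5,6-tetramethoxyphenyl}-5-methoxyindole-1-carboxylate, via aryllithium 17 (not isolated), via lithium hemiaminal adduct 18 (not isolated)
Conditions: t-BuLi (2.0 equiv), THF, –78 °C; then 7, –78 to –40 °C; aq. NH4Cl
Reagents that add atoms: none
Why: Weinreb ketone synthesis, in which bromine–lithium exchange at –78 °C outruns attack on or deprotonation beside the indole carbamate, and the methoxy-chelated aryllithium 17 adds to the amide to give the N,O-chelated adduct 18 (racemic, transient), which cannot over-add and releases ketone 19 only on aqueous quench.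

Step 7
Reactants: 19 tert-butyl 3-{4-[N-(tert-butoxycarbonyl)-N-(furan-2-yl)glycyl]-2,3,5,6-tetramethoxyphenyl}-5-methoxyindole-1-carboxylate; 20 ethynylmagnesium bromide
Product: 22 tert-butyl N-(furan-2-yl)-N-{2-hydroxy-2-[4-(1-tert-butoxycarbonyl-5-methoxyindol-3-yl)-2,3,5,6-tetramethoxyphenyl]but-3-yn-1-yl}carbamate (racemic), via bromomagnesium alkoxide 21 (not isolated)
Conditions: 20 (3 equiv), THF, –40 to 0 °C; aq. NH4Cl at 0 °C
Reagents that add atoms: none
Why: Grignard 1,2-addition of a small, weakly basic sp-carbon nucleophile to the shielded ketone, helped by magnesium chelation between the ketone and carbamate oxygens; the carbinol stereocentre forms racemic, which is acceptable because step 8 erases it, and the cold quench keeps alkoxide 21 from attacking the neighbouring Boc carbonyl.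

Step 8
Reactants: 22 tert-butyl N-(furan-2-yl)-N-{2-hydroxy-2-[4-(1-tert-butoxycarbonyl-5-methoxyindol-3-yl)-2,3,5,6-tetramethoxyphenyl]but-3-yn-1-yl}carbamate
Product: 27 3-[2,3,5,6-tetramethoxy-4-(5-methoxy-1H-indol-3-yl)phenyl]-1H-indol-5-ol (target), via oxa-bridged cycloadduct 23 (not isolated), via N-Boc 3-arylindoline-3,5-diol 24 (not isolated), via bis-Boc 5-hydroxyindole 25 (not isolated), via mono-Boc 5-hydroxyindole 26 (not isolated)
Conditions: o-dichlorobenzene (0.02 M, degassed), argon, microwave, 190 °C, sealed vessel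
Reagents that add atoms: none
Why: The electron-rich 2-amidofuran of 22 acts as diene and the tethered terminal alkyne as dienophile in a thermal intramolecular (4+2) cycloaddition that forms C3a–C7a and C4–C5 and gives oxa-bridged 23; the carbamate nitrogen then pushes open the C7a–O bond, loss of the C5 proton aromatises the six-membered ring to phenol 24, loss of water from the tertiary benzylic C3 carbinol gives indole 25, and both Boc groups fragment thermally to isobutene and CO2 through 26. The closest known reaction type is the intramolecular furan Diels–Alder reaction of N-Boc-2-aminofurans carrying a tethered alkynol, which aromatises in the same pot to 5-hydroxyindoles. The five-membered ring (N1, C2, C3, C3a, C7a) closes as the tether ring of the cycloaddition, exo to both the alkyne and the furan, and the six-membered ring (C3a, C4, C5, C6, C7, C7a) closes by concerted suprafacial addition of the two alkyne carbons across furan C2 and C5. No stereocentre has to be controlled, because the racemic carbinol centre and the bridgehead centres of 23 are all erased on aromatisation. The step needs regioselectivity, which the three-atom tether secures because only the inner alkyne carbon can reach the nitrogen-bearing furan carbon (hydroxyl at C5, aryl at C3), and it needs the folded conformer, which the fully substituted carbinol carbon with its bulky aryl group favours; the methoxyindole and the tetramethoxybenzene ring offer no competing diene or dienophile.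

Compound list

1 | 2-furoic acid | OC(=O)c1ccco1 | starting material
2 | furan-2-carbonyl azide | [N-]=[N+]=NC(=O)c1ccco1 | intermediate
3 | 2-isocyanatofuran | O=C=Nc1ccco1 | intermediate
4 | tert-butyl furan-2-ylcarbamate | CC(C)(C)OC(=O)Nc1ccco1 | intermediate
5 | 2-bromo-N-methoxy-N-methylacetamide | CON(C)C(=O)CBr | starting material
6 | sodium salt of 4 (N-sodio carbamate) | CC(C)(C)OC(=O)[N-]c1ccco1.[Na+] | intermediate
7 | tert-butyl furan-2-yl{2-[methoxy(methyl)amino]-2-oxoethyl}carbamate | CON(C)C(=O)CN(C(=O)OC(C)(C)C)c1ccco1 | intermediate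
8 | 1,2,4,5-tetramethoxybenzene | COc1cc(OC)c(OC)cc1OC | starting material
9 | 3-bromo-1,2,4,5-tetramethoxybenzene | COc1cc(OC)c(OC)c(Br)c1OC | intermediate
10 | 1,4-dibromo-2,3,5,6-tetramethoxybenzene | COc1c(Br)c(OC)c(OC)c(Br)c1OC | intermediate
11 | 5-methoxy-1H-indole | COc1ccc2[nH]ccc2c1 | starting material
12 | 3-iodo-5-methoxy-1H-indole | COc1ccc2[nH]cc(I)c2c1 | intermediate
13 | tert-butyl 3-iodo-5-methoxyindole-1-carboxylate | COc1ccc2c(c1)c(I)cn2C(=O)OC(C)(C)C | intermediate
14 | (4-bromo-2,3,5,6-tetramethoxyphenyl)lithium | [Li]c1c(OC)c(OC)c(Br)c(OC)c1OC | intermediate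
15 | (4-bromo-2,3,5,6-tetramethoxyphenyl)zinc chloride | Cl[Zn]c1c(OC)c(OC)c(Br)c(OC)c1OC | intermediate
16 | tert-butyl 3-(4-bromo-2,3,5,6-tetramethoxyphenyl)-5-methoxyindole-1-carboxylate | COc1ccc2c(c1)c(-c1c(OC)c(OC)c(Br)c(OC)c1OC)cn2C(=O)OC(C)(C)C | intermediate
17 | {4-[1-(tert-butoxycarbonyl)-5-methoxyindol-3-yl]-2,3,5,6-tetramethoxyphenyl}lithium | COc1ccc2c(c1)c(-c1c(OC)c(OC)c([Li])c(OC)c1OC)cn2C(=O)OC(C)(C)C | intermediate
18 | lithium 1-{4-[1-(tert-butoxycarbonyl)-5-methoxyindol-3-yl]-2,3,5,6-tetramethoxyphenyl}-2-[(tert-butoxycarbonyl)(furan-2-yl)amino]-1-[methoxy(methyl)amino]ethan-1-olate (racemic, stereocentre not specified) | CON(C)C(O[Li])(CN(C(=O)OC(C)(C)C)c1ccco1)c1c(OC)c(OC)c(-c2cn(C(=O)OC(C)(C)C)c3ccc(OC)cc23)c(OC)c1OC | intermediate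
19 | tert-butyl 3-{4-[N-(tert-butoxycarbonyl)-N-(furan-2-yl)glycyl]-2,3,5,6-tetramethoxyphenyl}-5-methoxyindole-1-carboxylate | CC(C)(C)OC(=O)N(CC(=O)c1c(OC)c(OC)c(-c2cn(C(=O)OC(C)(C)C)c3ccc(OC)cc23)c(OC)c1OC)c1ccco1 | intermediate
20 | ethynylmagnesium bromide | C#C[Mg]Br | starting material
21 | bromomagnesium alkoxide of 22 (racemic, one enantiomer drawn) | CC(C)(C)OC(=O)N(C[C@](O[Mg]Br)(C#C)c1c(OC)c(OC)c(-c2cn(C(=O)OC(C)(C)C)c3ccc(OC)cc23)c(OC)c1OC)c1ccco1 | intermediate
22 | tert-butyl N-(furan-2-yl)-N-{2-hydroxy-2-[4-(1-tert-butoxycarbonyl-5-methoxyindol-3-yl)-2,3,5,6-tetramethoxyphenyl]but-3-yn-1-yl}carbamate (racemic, one enantiomer drawn) | CC(C)(C)OC(=O)N(C[C@](O)(C#C)c1c(OC)c(OC)c(-c2cn(C(=O)OC(C)(C)C)c3ccc(OC)cc23)c(OC)c1OC)c1ccco1 | intermediate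
23 | tert-butyl 3-aryl-3-hydroxy-2,3-dihydro-5,7a-epoxyindole-1(5H)-carboxylate, aryl = 4-(1-Boc-5-methoxyindol-3-yl)-2,3,5,6-tetramethoxyphenyl (oxa-bridged cycloadduct; diastereomer mixture, stereocentres not specified because all are lost) | CC(C)(C)OC(=O)N1CC(O)(c4c(OC)c(OC)c(-c5cn(C(=O)OC(C)(C)C)c6ccc(OC)cc56)c(OC)c4OC)C2=CC3OC21C=C3 | intermediate
24 | tert-butyl 3-{4-[1-(tert-butoxycarbonyl)-5-methoxyindol-3-yl]-2,3,5,6-tetramethoxyphenyl}-3,5-dihydroxy-2,3-dihydroindole-1-carboxylate (racemic, stereocentre not specified) | CC(C)(C)OC(=O)N1CC(O)(c3c(OC)c(OC)c(-c4cn(C(=O)OC(C)(C)C)c5ccc(OC)cc45)c(OC)c3OC)c2cc(O)ccc21 | intermediate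
25 | tert-butyl 3-{4-[1-(tert-butoxycarbonyl)-5-methoxyindol-3-yl]-2,3,5,6-tetramethoxyphenyl}-5-hydroxyindole-1-carboxylate | CC(C)(C)OC(=O)n1cc(-c3c(OC)c(OC)c(-c4cn(C(=O)OC(C)(C)C)c5ccc(OC)cc45)c(OC)c3OC)c2cc(O)ccc21 | intermediate
26 | tert-butyl 3-[4-(5-hydroxy-1H-indol-3-yl)-2,3,5,6-tetramethoxyphenyl]-5-methoxyindole-1-carboxylate | COc1ccc2c(c1)c(-c1c(OC)c(OC)c(-c3c[nH]c4ccc(O)cc34)c(OC)c1OC)cn2C(=O)OC(C)(C)C | intermediate
27 | 3-[2,3,5,6-tetramethoxy-4-(5-methoxy-1H-indol-3-yl)phenyl]-1H-indol-5-ol | COc1ccc2[nH]cc(-c3c(OC)c(OC)c(-c4c[nH]c5ccc(O)cc45)c(OC)c3OC)c2c1 | target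

Total step count: 8
Longest linear sequence: 5 steps (steps 3, 5, 6, 7, 8 from 8; equally steps 4, 5, 6, 7, 8 from 11 or steps 1, 2, 6, 7, 8 from 1)

Steps most likely to fail

1. Step 8. The di-ortho-methoxyaryl group on the carbinol carbon may keep the alkyne away from the furan, so that cycloaddition is slower than thermal loss of the furyl carbamate and decomposition of the freed aminofuran; the remote carbamate may also leave incompletely. Fallback (cross-coupling in place of cycloaddition), which sets out from 16 and comes back at 25: commercial 5-(benzyloxy)indole is iodinated as in step 4 to 5-(benzyloxy)-3-iodo-1H-indole F1 and protected to tert-butyl 5-(benzyloxy)-3-iodoindole-1-carboxylate F2. Aryllithium 17, generated from 16 as in step 6, is transmetalated with ZnCl2 to {4-[1-(tert-butoxycarbonyl)-5-methoxyindol-3-yl]-2,3,5,6-tetramethoxyphenyl}zinc chloride F3. Negishi coupling of F3 with F2 under Pd(PPh3)4 in THF should give tert-butyl 5-(benzyloxy)-3-{4-[1-(tert-butoxycarbonyl)-5-methoxyindol-3-yl]-2,3,5,6-tetramethoxyphenyl}indole-1-carboxylate F4. Hydrogenolysis (H2, Pd/C, EtOAc) should give 25, which on heating at 180 °C loses both Boc groups through 26 to give 27.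

2. Step 6. The alkyllithium may attack the indole carbamate or deprotonate indole C2 during the exchange, and the hindered aryllithium may enolise the amide instead of adding to it. Fallback (acylation before the indole is attached), which sets out from 10, 7 and 13 and comes back at 19: dibromide 10 is monolithiated to 14 as in step 5 and treated with 7 at –78 °C. This gives, through lithium 1-(4-bromo-2,3,5,6-tetramethoxyphenyl)-2-[(tert-butoxycarbonyl)(furan-2-yl)amino]-1-[methoxy(methyl)amino]ethan-1-olate F5, the ketone tert-butyl [2-(4-bromo-2,3,5,6-tetramethoxyphenyl)-2-oxoethyl](furan-2-yl)carbamate F6. Iodide 13 is converted by Miyaura borylation (B2pin2, KOAc, PdCl2(dppf), dioxane, 80 °C) into tert-butyl 5-methoxy-3-(4,4,5,5-tetramethyl-1,3,2-dioxaborolan-2-yl)indole-1-carboxylate F7. Suzuki–Miyaura coupling of F6 with F7 (Pd(OAc)2, SPhos, K3PO4, toluene–water, 80 °C) should deliver 19.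

3. Step 7. The Grignard reagent may enolise the α-amino ketone instead of adding to the shielded carbonyl, and the alkoxide may cyclise onto the neighbouring carbamate with loss of tert-butoxide. Fallback (the two carbon groups are attached to the carbinol carbon in the opposite order, replacing steps 6 and 7), which sets out from 7 and 16 and comes back at 22: lithium (trimethylsilyl)acetylide (trimethylsilylacetylene, n-BuLi, THF, –78 °C) is added to 7. This gives, through lithium 1-[(tert-butoxycarbonyl)(furan-2-yl)amino]-2-[methoxy(methyl)amino]-4-(trimethylsilyl)but-3-yn-2-olate F8, the small and highly electrophilic ynone tert-butyl furan-2-yl[2-oxo-4-(trimethylsilyl)but-3-yn-1-yl]carbamate F9. Aryllithium 17 (from 16, t-BuLi, –78 °C) then adds 1,2 to F9 to give the lithium alkoxide of the silylated alkynol F10, which is quenched at –78 °C to tert-butyl furan-2-yl{2-hydroxy-2-[4-(1-tert-butoxycarbonyl-5-methoxyindol-3-yl)-2,3,5,6-tetramethoxyphenyl]-4-(trimethylsilyl)but-3-yn-1-yl}carbamate F11 (racemic). K2CO3 in MeOH at 0 °C removes the silyl group and should give 22.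

Further compounds

F1 | step 8 | 5-(benzyloxy)-3-iodo-1H-indole | Ic1c[nH]c2ccc(OCc3ccccc3)cc12
F2 | step 8 | tert-butyl 5-(benzyloxy)-3-iodoindole-1-carboxylate | CC(C)(C)OC(=O)n1cc(I)c2cc(OCc3ccccc3)ccc21
F3 | step 8 | {4-[1-(tert-butoxycarbonyl)-5-methoxyindol-3-yl]-2,3,5,6-tetramethoxyphenyl}zinc chloride | COc1ccc2c(c1)c(-c1c(OC)c(OC)c([Zn]Cl)c(OC)c1OC)cn2C(=O)OC(C)(C)C
F4 | step 8 | tert-butyl 5-(benzyloxy)-3-{4-[1-(tert-butoxycarbonyl)-5-methoxyindol-3-yl]-2,3,5,6-tetramethoxyphenyl}indole-1-carboxylate | COc1ccc2c(c1)c(-c1c(OC)c(OC)c(-c3cn(C(=O)OC(C)(C)C)c4ccc(OCc5ccccc5)cc34)c(OC)c1OC)cn2C(=O)OC(C)(C)C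
F5 | step 6 | lithium 1-(4-bromo-2,3,5,6-tetramethoxyphenyl)-2-[(tert-butoxycarbonyl)(furan-2-yl)amino]-1-[methoxy(methyl)amino]ethan-1-olate (racemic) | CON(C)C(O[Li])(CN(C(=O)OC(C)(C)C)c1ccco1)c1c(OC)c(OC)c(Br)c(OC)c1OC
F6 | step 6 | tert-butyl [2-(4-bromo-2,3,5,6-tetramethoxyphenyl)-2-oxoethyl](furan-2-yl)carbamate | CC(C)(C)OC(=O)N(CC(=O)c1c(OC)c(OC)c(Br)c(OC)c1OC)c1ccco1
F7 | step 6 | tert-butyl 5-methoxy-3-(4,4,5,5-tetramethyl-1,3,2-dioxaborolan-2-yl)indole-1-carboxylate | COc1ccc2c(c1)c(B1OC(C)(C)C(C)(C)O1)cn2C(=O)OC(C)(C)C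
F8 | step 7 | lithium 1-[(tert-butoxycarbonyl)(furan-2-yl)amino]-2-[methoxy(methyl)amino]-4-(trimethylsilyl)but-3-yn-2-olate (racemic) | CON(C)C(O[Li])(CN(C(=O)OC(C)(C)C)c1ccco1)C#C[Si](C)(C)C
F9 | step 7 | tert-butyl furan-2-yl[2-oxo-4-(trimethylsilyl)but-3-yn-1-yl]carbamate | CC(C)(C)OC(=O)N(CC(=O)C#C[Si](C)(C)C)c1ccco1
F10 | step 7 | lithium alkoxide of F11 (racemic) | CC(C)(C)OC(=O)N(CC(O[Li])(C#C[Si](C)(C)C)c1c(OC)c(OC)c(-c2cn(C(=O)OC(C)(C)C)c3ccc(OC)cc23)c(OC)c1OC)c1ccco1
F11 | step 7 | tert-butyl furan-2-yl{2-hydroxy-2-[4-(1-tert-butoxycarbonyl-5-methoxyindol-3-yl)-2,3,5,6-tetramethoxyphenyl]-4-(trimethylsilyl)but-3-yn-1-yl}carbamate (racemic) | CC(C)(C)OC(=O)N(CC(O)(C#C[Si](C)(C)C)c1c(OC)c(OC)c(-c2cn(C(=O)OC(C)(C)C)c3ccc(OC)cc23)c(OC)c1OC)c1ccco1
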